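Ring A is numbered C1–C5/C10 and ring B C5–C10 (labdane numbering). The route rests on cutting ring B at C5–C6 and C7–C8, so that the C6–C7 ethano bridge is methyl acrylate. In one pot it is clipped between C5, released as the regiodefined enolate of a ring A C4 ketone (C4 is the future quaternary carbon), and C8, the future methylidene-bearing carbon, held as an ester on the C10 acetate arm (tandem Michael–Dieckmann). The precursor is a monocyclic enol acetate from asymmetric conjugate methylation, which fixes C10. The trans-decalin product, with a free C4 ketone and a C7/C8 β-keto ester, lets C4 become C(CH2OAc)2, C9 be alkylated and C8 be methylenated.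

Key step: step 3

Remark: labdane numbering also denotes C17 (methylidene carbon on C8), C18/C19 (the CH2OAc carbons on C4), C20 (methyl on C10) and C11–C16 (side chain on C9); (2E)-3-methylpent-2-en-4-yn-1-ol is assumed to be purchasable as the pure E isomer.

Step 1
Reactants: 1 3-ethoxycyclohex-2-en-1-one; 2 methyl acetate
Product: 4 methyl 2-(3-oxocyclohex-1-en-1-yl)acetate, via tertiary carbinol 3 (not isolated)
Conditions: 2, LiN(iPr)2, THF, −78 °C; 1, −78 → 0 °C; then 2 M HCl, 25 °C
Reagents that add atoms: water, O
Why: 1,2-Addition of the ester enolate to the vinylogous ester, followed by acid-induced enol ether hydrolysis and dehydration of carbinol 3 (Stork–Danheiser-type transposition), should give the 3-substituted enone, which has no stereocentre.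

Step 2
Reactants: 4 methyl 2-(3-oxocyclohex-1-en-1-yl)acetate
Product: 6 methyl 2-[(1S)-3-acetoxy-1-methylcyclohex-2-en-1-yl]acetate, via dimethylaluminium enolate 5 (not isolated)
Conditions: AlMe3 (1.5 equiv), copper thiophene-2-carboxylate (2 mol %), chiral BINOL-derived phosphoramidite ligand (4 mol %, the enantiomer that gives (S)-6), Et2O, −30 °C; then Ac2O, −30 → 0 °C
Reagents that add atoms: trimethylaluminium, C[Al](C)C; acetic anhydride, CC(=O)OC(C)=O
Why: Copper-catalysed asymmetric conjugate addition of AlMe3 to β,β-disubstituted cyclohexenones is an established route to all-carbon quaternary centres, the ligand enantiomer being chosen so that methyl adds to the enone face that gives the required C10 configuration, and O-acetylation of aluminium enolate 5 stores the C4–C5 enolate regiochemistry in an isolable form.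

Step 3
Reactants: 6 methyl 2-[(1S)-3-acetoxy-1-methylcyclohex-2-en-1-yl]acetate; 7 methyl acrylate
Product: 10 methyl (4aS,8aS)-4a-methyl-3,8-dioxodecahydronaphthalene-2-carboxylate, via potassium enolate 8 (not isolated), via Michael adduct ester enolate 9 (not isolated)
Conditions: KOtBu (1.0 equiv), THF, −78 °C; 7 (1.1 equiv, slow addition), −78 → 0 °C; KOMe (0.2 equiv), MeOH, 25 °C; AcOH
Reagents that add atoms: none
Why: tert-Butoxide cleaves the enol acetate to the regiodefined potassium enolate 8, whose C5 adds to the β-carbon of 7 (C5–C6 bond), and the resulting ester enolate 9 attacks the C8 ester carbonyl on the adjacent C10 arm (C7–C8 bond), expelling methoxide, which deprotonates the new β-keto ester and so pulls the sequence forward. The closest known reaction type is the tandem Michael–Dieckmann annulation of ketone enolates with acrylates (a Michael-initiated ring closure, formally an anionic [4+2] annulation). Ring B is closed by a 6-(enolexo)-exo-trig acyl substitution. The only new persistent stereocentre, C5, is α to the C4 ketone and is therefore set under thermodynamic control by the catalytic methoxide: the trans-fused isomer, with C6 equatorial on ring A and the axial C10 methyl facing only two axial hydrogens because C4 and C8 are trigonal, should predominate, and any cis-fused epimer can be separated and re-equilibrated; C7 is an enolised, inconsequential centre and C10 is untouched. The step needs reaction at C5 rather than C3, which the enol acetate stored in step 2 guarantees; it needs Michael addition rather than acrylate oligomerisation, which the fast six-membered Dieckmann trap of 9 favours; and it needs acylation of C7 rather than of C9, which follows because the enolate is generated at C7 while C9 is a neopentyl methylene. The product carries two differentiated carbonyl groups, a free C4 ketone and an enolised C7/C8 β-keto ester, on which the rest of the route depends.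

Step 4
Reactants: 10 methyl (4aS,8aS)-4a-methyl-3,8-dioxodecahydronaphthalene-2-carboxylate
Product: 11 methyl (4aS,8aS)-8-(methoxymethylidene)-4a-methyl-3-oxodecahydronaphthalene-2-carboxylate
Conditions: MeOCH2PPh3Cl (3.5 equiv), KN(SiMe3)2 (3.3 equiv), THF, 0 → 25 °C; AcOH (1 equiv)
Reagents that add atoms: (methoxymethyl)triphenylphosphonium chloride, COC[P+](c1ccccc1)(c1ccccc1)c1ccccc1.[Cl-]
Why: In this Wittig olefination the first equivalent of ylide deprotonates the β-keto ester, whose enolate is inert, so that only the C4 ketone should be converted into the enol ether, which introduces C18, masks C4 against the later base steps and leaves C5 and C10 untouched.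

Step 5
Reactants: 12 (2E)-3-methylpent-2-en-4-yn-1-ol
Product: 13 (2E)-3-methylpenta-2,4-dien-1-ol
Conditions: H2 (1 atm, one equivalent taken up), Pd/CaCO3 poisoned with Pb(OAc)2 (Lindlar catalyst), quinoline, EtOAc, 0 °C
Reagents that add atoms: none
Why: Lindlar semihydrogenation should reduce the terminal alkyne to the vinyl group and stop there, leaving the E-trisubstituted alkene and its geometry untouched.

Step 6
Reactants: 13 (2E)-3-methylpenta-2,4-dien-1-ol
Product: 14 (3E)-5-bromo-3-methylpenta-1,3-diene
Conditions: PBr3 (0.4 equiv), Et2O, −10 °C, dark; used without storage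
Reagents that add atoms: phosphorus tribromide, BrP(Br)Br
Why: PBr3 should convert the primary allylic alcohol into the bromide by SN2-type substitution at low temperature, the conjugated primary bromide being also the thermodynamically favoured allylic isomer, so that the E geometry is retained.

Step 7
Reactants: 11 methyl (4aS,8aS)-8-(methoxymethylidene)-4a-methyl-3-oxodecahydronaphthalene-2-carboxylate; 14 (3E)-5-bromo-3-methylpenta-1,3-diene
Product: 16 methyl (4aR,8aS)-8-(methoxymethylidene)-4a-methyl-4-[(2E)-3-methylpenta-2,4-dien-1-yl]-3-oxodecahydronaphthalene-2-carboxylate, via dilithium dianion 15 (not isolated)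
Conditions: LiN(iPr)2 (2.2 equiv), THF, −78 → 0 °C; 14 (1.1 equiv), −78 → −20 °C; AcOH
Reagents that add atoms: none
Why: γ-Alkylation of a β-keto ester dianion: after deprotonation of C7 the second deprotonation can only occur at C9, and this more basic terminus of dianion 15 should attack the primary allylic bromide by SN2, the C9 configuration formed being irrelevant because it is equilibrated in step 8.

Step 8
Reactants: 16 methyl (4aR,8aS)-8-(methoxymethylidene)-4a-methyl-4-[(2E)-3-methylpenta-2,4-dien-1-yl]-3-oxodecahydronaphthalene-2-carboxylate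
Product: 17 (1S,4aS,8aR)-5-(methoxymethylidene)-8a-methyl-1-[(2E)-3-methylpenta-2,4-dien-1-yl]octahydronaphthalen-2(1H)-one
Conditions: LiCl (3 equiv), H2O (2 equiv), DMSO, 140 °C; then NaOMe (0.2 equiv), MeOH, 25 °C
Reagents that add atoms: none
Why: Krapcho dealkoxycarbonylation should remove the C7 ester under neutral conditions that spare the enol ether and the diene, and catalytic methoxide then equilibrates the enolisable C9 centre to the epimer with the side chain equatorial and cis to the C10 methyl, the thermodynamically preferred arrangement on the trans-decalin and the one required.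

Step 9
Reactants: 17 (1S,4aS,8aR)-5-(methoxymethylidene)-8a-methyl-1-[(2E)-3-methylpenta-2,4-dien-1-yl]octahydronaphthalen-2(1H)-one
Product: 18 (1R,4aS,8aS)-5-(methoxymethylidene)-8a-methyl-2-methylidene-1-[(2E)-3-methylpenta-2,4-dien-1-yl]decahydronaphthalene
Conditions: Ph3PCH3Br (3 equiv), KOtBu (2.8 equiv), toluene, 25 → 80 °C
Reagents that add atoms: methyltriphenylphosphonium bromide, C[P+](c1ccccc1)(c1ccccc1)c1ccccc1.[Br-]
Why: Wittig methylenation with excess ylide at elevated temperature is the standard way to convert hindered 8-oxo decalins of this type into the exocyclic methylene, the enol ether and diene being inert and C9 remaining in its thermodynamic configuration.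

Step 10
Reactants: 18 (1R,4aS,8aS)-5-(methoxymethylidene)-8a-methyl-2-methylidene-1-[(2E)-3-methylpenta-2,4-dien-1-yl]decahydronaphthalene
Product: 19 (4aR,5R,8aR)-4a-methyl-6-methylidene-5-[(2E)-3-methylpenta-2,4-dien-1-yl]decahydronaphthalene-1-carbaldehyde
Conditions: TsOH·H2O (0.1 equiv), acetone/H2O (10:1), 25 °C
Reagents that add atoms: water, O
Why: Acid-catalysed hydrolysis of the methyl enol ether (second stage of the Wittig homologation) should release the C4 carbaldehyde far faster than the exocyclic alkene or the diene can isomerise, and the new C4 centre is inconsequential because it becomes a non-stereogenic quaternary carbon in step 11.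

Step 11
Reactants: 19 (4aR,5R,8aR)-4a-methyl-6-methylidene-5-[(2E)-3-methylpenta-2,4-dien-1-yl]decahydronaphthalene-1-carbaldehyde
Product: 21 [(4aS,5R,8aS)-4a-methyl-6-methylidene-5-[(2E)-3-methylpenta-2,4-dien-1-yl]octahydronaphthalene-1,1(2H)-diyl]dimethanol, via hydroxy aldehyde 20 (not isolated)
Conditions: aq. CH2O (37 %, 10 equiv), KOH (3 equiv), MeOH, 60 °C
Reagents that add atoms: formaldehyde, C=O
Why: Tollens condensation: hydroxide-mediated aldol reaction of the only enolisable position, C4, with formaldehyde gives hydroxy aldehyde 20, which a second formaldehyde reduces by crossed Cannizzaro hydride transfer, so that C4 ends as a quaternary carbon bearing two identical CH2OH groups.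

Step 12
Reactants: 21 [(4aS,5R,8aS)-4a-methyl-6-methylidene-5-[(2E)-3-methylpenta-2,4-dien-1-yl]octahydronaphthalene-1,1(2H)-diyl]dimethanol
Product: 22 [(4aS,5R,8aS)-4a-methyl-6-methylidene-5-[(2E)-3-methylpenta-2,4-dien-1-yl]octahydronaphthalene-1,1(2H)-diyl]bis(methylene) diacetate
Conditions: Ac2O (4 equiv), pyridine, DMAP (0.1 equiv), CH2Cl2, 25 °C
Reagents that add atoms: acetic anhydride, CC(=O)OC(C)=O
Why: DMAP-catalysed acylation of the two primary neopentyl alcohols should give the diacetate without touching any stereocentre.

Compound list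
1 | 3-ethoxycyclohex-2-en-1-one | CCOC1=CC(=O)CCC1 | starting material
2 | methyl acetate | COC(C)=O | starting material
3 | methyl 2-(3-ethoxy-1-hydroxycyclohex-2-en-1-yl)acetate (racemic tertiary carbinol) | CCOC1=CC(O)(CC(=O)OC)CCC1 | intermediate
4 | methyl 2-(3-oxocyclohex-1-en-1-yl)acetate | COC(=O)CC1=CC(=O)CCC1 | intermediate
5 | methyl 2-{(1S)-3-[(dimethylalumanyl)oxy]-1-methylcyclohex-2-en-1-yl}acetate (aluminium enolate) | C1CCC(O[Al](C)C)=C[C@@]1(CC(=O)OC)C | intermediate
6 | methyl 2-[(1S)-3-acetoxy-1-methylcyclohex-2-en-1-yl]acetate | C1CCC(OC(C)=O)=C[C@@]1(CC(=O)OC)C | intermediate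
7 | methyl acrylate | C=CC(=O)OC | starting material
8 | potassium (3S)-3-(2-methoxy-2-oxoethyl)-3-methylcyclohex-1-en-1-olate | C1CCC(O[K])=C[C@@]1(CC(=O)OC)C | intermediate
9 | potassium ester enolate of methyl 3-[(2S)-2-(2-methoxy-2-oxoethyl)-2-methyl-6-oxocyclohexyl]propanoate (Michael adduct, epimers at the ring carbon bearing the propanoate chain) | C1CCC(=O)C(CC=C(OC)O[K])[C@@]1(CC(=O)OC)C | intermediate
10 | methyl (4aS,8aS)-4a-methyl-3,8-dioxodecahydronaphthalene-2-carboxylate (trans-fused; labdane 5S,10S; C2 epimers in equilibrium with the enol) | C1C(=O)C(C(=O)OC)C[C@@H]2C(=O)CCC[C@@]12C | intermediate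
11 | methyl (4aS,8aS)-8-(methoxymethylidene)-4a-methyl-3-oxodecahydronaphthalene-2-carboxylate (E/Z enol ether) | C1C(=O)C(C(=O)OC)C[C@@H]2C(=COC)CCC[C@@]12C | intermediate
12 | (2E)-3-methylpent-2-en-4-yn-1-ol | C#C/C(C)=C/CO | starting material
13 | (2E)-3-methylpenta-2,4-dien-1-ol | C=C/C(C)=C/CO | intermediate
14 | (3E)-5-bromo-3-methylpenta-1,3-diene | C=C/C(C)=C/CBr | intermediate
15 | dilithium dianion of 11 (dienediolate, deprotonated at C7 and C9; C5 and C10 as in 11) | C1=C(O[Li])C(=C(OC)O[Li])C[C@@H]2C(=COC)CCC[C@@]12C | intermediate
16 | methyl (4aR,8aS)-8-(methoxymethylidene)-4a-methyl-4-[(2E)-3-methylpenta-2,4-dien-1-yl]-3-oxodecahydronaphthalene-2-carboxylate (epimers at C2 and C4; ring fusion as in 11) | C=C/C(C)=C/CC1C(=O)C(C(=O)OC)C[C@@H]2C(=COC)CCC[C@@]12C | intermediate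
17 | (1S,4aS,8aR)-5-(methoxymethylidene)-8a-methyl-1-[(2E)-3-methylpenta-2,4-dien-1-yl]octahydronaphthalen-2(1H)-one (trans-fused, side chain equatorial and cis to the angular methyl) | C=C/C(C)=C/C[C@@H]1C(=O)CC[C@@H]2C(=COC)CCC[C@@]12C | intermediate
18 | (1R,4aS,8aS)-5-(methoxymethylidene)-8a-methyl-2-methylidene-1-[(2E)-3-methylpenta-2,4-dien-1-yl]decahydronaphthalene | C=C/C(C)=C/C[C@@H]1C(=C)CC[C@@H]2C(=COC)CCC[C@@]12C | intermediate
19 | (4aR,5R,8aR)-4a-methyl-6-methylidene-5-[(2E)-3-methylpenta-2,4-dien-1-yl]decahydronaphthalene-1-carbaldehyde (C1 epimers) | C=C/C(C)=C/C[C@@H]1C(=C)CC[C@@H]2C(C=O)CCC[C@@]12C | intermediate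
20 | (4aS,5R,8aS)-1-(hydroxymethyl)-4a-methyl-6-methylidene-5-[(2E)-3-methylpenta-2,4-dien-1-yl]decahydronaphthalene-1-carbaldehyde (C1 epimers) | C=C/C(C)=C/C[C@@H]1C(=C)CC[C@@H]2C(C=O)(CO)CCC[C@@]12C | intermediate
21 | [(4aS,5R,8aS)-4a-methyl-6-methylidene-5-[(2E)-3-methylpenta-2,4-dien-1-yl]octahydronaphthalene-1,1(2H)-diyl]dimethanol | C=C/C(C)=C/C[C@@H]1C(=C)CC[C@@H]2C(CO)(CO)CCC[C@@]12C | intermediate
22 | [(4aS,5R,8aS)-4a-methyl-6-methylidene-5-[(2E)-3-methylpenta-2,4-dien-1-yl]octahydronaphthalene-1,1(2H)-diyl]bis(methylene) diacetate (CNP0129553.1; labdane 5S,9R,10S) | C=C/C(C)=C/C[C@@H]1C(=C)CC[C@@H]2C(COC(C)=O)(COC(C)=O)CCC[C@@]12C | target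

Total step count: 12. Longest linear sequence: 10 steps (steps 1–4 and 7–12; steps 5 and 6 prepare the side-chain bromide).

Steps most likely to fail

Step 3 (key step). Conjugate addition at the neopentyl-flanked C5 may lose out to anionic oligomerisation of 7 or to proton transfer that scrambles the enolate regiochemistry, and equilibration may leave a sizeable share of the cis-fused epimer. Fallback: the two bond formations are uncoupled and the first is moved from anionic to Lewis acid activation. Starting from 4, the conjugate methylation of step 2 is quenched with Me3SiOTf instead of Ac2O to give methyl 2-[(1S)-1-methyl-3-(trimethylsilyloxy)cyclohex-2-en-1-yl]acetate F1. TiCl4-mediated Mukaiyama–Michael addition of F1 to 7 (CH2Cl2, −78 °C) should give methyl 3-[(2S)-2-(2-methoxy-2-oxoethyl)-2-methyl-6-oxocyclohexyl]propanoate F2. NaOMe in MeOH then effects the Dieckmann closure and the C5 equilibration as a separate, individually tunable operation, and the route is rejoined at 10.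

Step 7. The second deprotonation at the neopentyl C9 methylene may be incomplete, and the dianion may be alkylated at C7 or on oxygen or attack the dienyl bromide in the SN2′ sense. Fallback: the side chain is attached before ring B exists, by ordinary ester enolate alkylation. From 4, conjugate methylation with Et3SiOTf quench gives methyl 2-[(1S)-1-methyl-3-(triethylsilyloxy)cyclohex-2-en-1-yl]acetate F3. LiN(iPr)2 at −78 °C (the ester α-position is the only acidic site) and 14 should give methyl (4E)-5-methyl-2-[(1R)-1-methyl-3-(triethylsilyloxy)cyclohex-2-en-1-yl]hepta-4,6-dienoate F4 as an epimer mixture at the new centre. Fluoride-triggered (Bu4NF, THF) Michael–Dieckmann annulation with 7 then gives methyl (4aR,8aS)-4a-methyl-4-[(2E)-3-methylpenta-2,4-dien-1-yl]-3,8-dioxodecahydronaphthalene-2-carboxylate F5. Its C4 ketone is methoxymethylenated as in step 4 to return to 16, and C9 is equilibrated in step 8 as before.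

Step 11. At the doubly α-branched aldehyde, retro-aldol loss of formaldehyde and slow crossed-Cannizzaro hydride transfer may stall the reaction at the hydroxy aldehyde stage or divert it to formate esters. Fallback: aldol reaction and reduction are separated. 19 is hydroxymethylated with aqueous CH2O and K2CO3 in MeOH at 25 °C, hydroxy aldehyde 20 is isolated and then reduced with NaBH4 in MeOH at 0 °C to 21; no compound outside the list arises.

Further compounds
F1 | step 3 | methyl 2-[(1S)-1-methyl-3-(trimethylsilyloxy)cyclohex-2-en-1-yl]acetate | C1CCC(O[Si](C)(C)C)=C[C@@]1(CC(=O)OC)C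
F2 | step 3 | methyl 3-[(2S)-2-(2-methoxy-2-oxoethyl)-2-methyl-6-oxocyclohexyl]propanoate (epimers at ring C1) | C1CCC(=O)C(CCC(=O)OC)[C@@]1(CC(=O)OC)C
F3 | step 7 | methyl 2-[(1S)-1-methyl-3-(triethylsilyloxy)cyclohex-2-en-1-yl]acetate | C1CCC(O[Si](CC)(CC)CC)=C[C@@]1(CC(=O)OC)C
F4 | step 7 | methyl (4E)-5-methyl-2-[(1R)-1-methyl-3-(triethylsilyloxy)cyclohex-2-en-1-yl]hepta-4,6-dienoate (epimers at C2) | C1CCC(O[Si](CC)(CC)CC)=C[C@@]1(C(C/C=C(C)/C=C)C(=O)OC)C
F5 | step 7 | methyl (4aR,8aS)-4a-methyl-4-[(2E)-3-methylpenta-2,4-dien-1-yl]-3,8-dioxodecahydronaphthalene-2-carboxylate (epimers at C2 and C4) | C=C/C(C)=C/CC1C(=O)C(C(=O)OC)C[C@@H]2C(=O)CCC[C@@]12C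
F0 | step 11 | none | none
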